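**Retrosynthetic overview**
- The last step only releases the 7,8-diol from its acetonide. Before that, ring A (carbocycle) and ring B (pyran) are made in one operation from an acyclic hydroxy keto-ynone.
- In that operation ring A closes first (C5–C4a bond, methyl-ketone enolate adding 6-exo-dig to the ynone), then ring B (O2–C3 bond, cyclodehydration of the C1 hydroxyl onto the C3 carbonyl).
- The ynone comes from a three-component carbonylative coupling: core alkyne (C4) + CO (C3) + side-chain (E)-vinyl iodide (C1').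
- Both halves start from tiglic aldehyde: iridium-catalysed anti-(hydroxymethyl)allylation sets C8/C8a, anti-crotylation sets C4'/C5'.
- Each tertiary carbinol (C7, C3') comes from a chelation-controlled Grignard addition to an α-hydroxy methyl ketone made by ozonolysis; the C8a alkyne comes from the vinyl group (ozonolysis, then Ohira–Bestmann).

Assumption: (R)-SEGPHOS is written for both iridium-catalysed couplings on the understanding that it gives the (R)-carbinol from aldehyde 1; if the sense is the reverse, (S)-SEGPHOS is used in both steps.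

Atom labels (C1–C8a, C1'–C7') follow the numbering of the target.

**Step 1**
Reactants: 1 (E)-2-methylbut-2-enal (tiglic aldehyde); 2 4-vinyl-1,3-dioxolan-2-one (racemic)
Product: 3 (2S,3R,4E)-2-ethenyl-4-methylhex-4-ene-1,3-diol
Conditions: [Ir(cod)Cl]2 (2.5 mol%), (R)-SEGPHOS (5 mol%), 4-cyano-3-nitrobenzoic acid (10 mol%), K3PO4 (5 mol%), i-PrOH (2 equiv), THF, 70 °C
Reagents that add atoms: none
Why: Krische-type iridium-catalysed transfer-hydrogenative carbonyl (hydroxymethyl)allylation, in which ionisation and decarboxylation of 2 give an (E)-σ-allyliridium alkoxide that adds to 1 through a closed chair transition state, so the C8 hydroxyl and the C8a hydroxymethyl end up anti and the ligand fixes C8 (R) and C8a (S).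

**Step 2**
Reactants: 3 (2S,3R,4E)-2-ethenyl-4-methylhex-4-ene-1,3-diol
Product: 4 (2E,4R,5S)-5-{[(tert-butyldimethylsilyl)oxy]methyl}-3-methylhepta-2,6-dien-4-ol
Conditions: TBSCl (1.05 equiv), imidazole, CH2Cl2, −20 to 0 °C
Reagents that add atoms: tert-butyldimethylsilyl chloride CC(C)(C)[Si](C)(C)Cl
Why: Silylation is selective for the unhindered primary hydroxyl over the secondary allylic one, leaving the C8 hydroxyl free to chelate in step 4.

**Step 3**
Reactants: 4 (2E,4R,5S)-5-{[(tert-butyldimethylsilyl)oxy]methyl}-3-methylhepta-2,6-dien-4-ol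
Product: 5 (3R,4S)-4-{[(tert-butyldimethylsilyl)oxy]methyl}-3-hydroxyhex-5-en-2-one
Conditions: O3 (1.0 equiv, Sudan Red 7B end point), pyridine (3 equiv), CH2Cl2, −78 °C
Reagents that add atoms: ozone [O-][O+]=O
Why: Pyridine-mediated reductive ozonolysis in which the electron-rich trisubstituted alkene is consumed much faster than the monosubstituted vinyl group, giving the methyl ketone directly without touching C8 or C8a.

**Step 4**
Reactants: 5 (3R,4S)-4-{[(tert-butyldimethylsilyl)oxy]methyl}-3-hydroxyhex-5-en-2-one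
Product: 6 (3R,4R,5S)-5-{[(tert-butyldimethylsilyl)oxy]methyl}-2,3-dimethylhepta-1,6-diene-3,4-diol
Conditions: isopropenylmagnesium bromide (3 equiv), THF, −78 to −20 °C; aq NH4Cl
Reagents that add atoms: isopropenylmagnesium bromide CC(=C)[Mg]Br
Why: Cram-chelate-controlled Grignard addition, in which the magnesium alkoxide of the C8 hydroxyl holds the ketone in a five-membered chelate and the nucleophile enters anti to the C8a branch, giving the 7,8-syn diol with C7 as required.

**Step 5**
Reactants: 6 (3R,4R,5S)-5-{[(tert-butyldimethylsilyl)oxy]methyl}-2,3-dimethylhepta-1,6-diene-3,4-diol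
Product: 7 tert-butyldimethyl{[(2S)-2-[(4R,5R)-2,2,5-trimethyl-5-(prop-1-en-2-yl)-1,3-dioxolan-4-yl]but-3-en-1-yl]oxy}silane
Conditions: 2,2-dimethoxypropane, PPTS (cat.), CH2Cl2, rt
Reagents that add atoms: 2,2-dimethoxypropane COC(C)(C)OC
Why: Acid-catalysed transketalisation on the only 1,2-diol, which masks the tertiary C7 hydroxyl that would otherwise add 5-exo to the ynone in step 14.

**Step 6**
Reactants: 7 tert-butyldimethyl{[(2S)-2-[(4R,5R)-2,2,5-trimethyl-5-(prop-1-en-2-yl)-1,3-dioxolan-4-yl]but-3-en-1-yl]oxy}silane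
Product: 8 (2S)-2-[(4R,5S)-5-acetyl-2,2,5-trimethyl-1,3-dioxolan-4-yl]-3-[(tert-butyldimethylsilyl)oxy]propanal
Conditions: O3, pyridine (6 equiv), CH2Cl2, −78 °C; used crude
Reagents that add atoms: ozone [O-][O+]=O
Why: Reductive ozonolysis of both terminal alkenes gives the C6 methyl ketone (flanked by quaternary C7, so no epimerisable centre) and the C4a aldehyde under non-basic conditions that preserve C8a.

**Step 7**
Reactants: 8 (2S)-2-[(4R,5S)-5-acetyl-2,2,5-trimethyl-1,3-dioxolan-4-yl]-3-[(tert-butyldimethylsilyl)oxy]propanal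
Product: 9 1-[(4S,5R)-5-[(2S)-1-[(tert-butyldimethylsilyl)oxy]but-3-yn-2-yl]-2,2,4-trimethyl-1,3-dioxolan-4-yl]ethan-1-one
Conditions: dimethyl (1-diazo-2-oxopropyl)phosphonate, K2CO3, MeOH, 0 °C
Reagents that add atoms: dimethyl (1-diazo-2-oxopropyl)phosphonate CC(=O)C(=[N+]=[N-])P(=O)(OC)OC
Why: Ohira–Bestmann (Seyferth–Gilbert) homologation, which is selective for the aldehyde over the hindered ketone and mild enough at 0 °C to keep the α-stereocentre C8a, which then becomes a configurationally stable propargylic carbon.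

**Step 8**
Reactants: 1 (E)-2-methylbut-2-enal (tiglic aldehyde); 10 but-3-en-2-yl acetate (racemic)
Product: 11 (3R,4R,5E)-3,5-dimethylhepta-1,5-dien-4-ol
Conditions: [Ir(cod)Cl]2 (2.5 mol%), (R)-SEGPHOS (5 mol%), 4-cyano-3-nitrobenzoic acid (10 mol%), Cs2CO3 (20 mol%), i-PrOH (2 equiv), THF, 90 °C
Reagents that add atoms: none
Why: Krische-type iridium-catalysed transfer-hydrogenative anti-crotylation through the (E)-σ-crotyliridium chair transition state, setting C4' (R) and C5' (R) with the hydroxyl and methyl anti.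

**Step 9**
Reactants: 11 (3R,4R,5E)-3,5-dimethylhepta-1,5-dien-4-ol
Product: 12 (2E,4R,5R)-3,5-dimethylhept-2-en-4-ol
Conditions: H2 (1 atm), RhCl(PPh3)3 (3 mol%), benzene/EtOH, rt
Reagents that add atoms: none
Why: Homogeneous hydrogenation with RhCl(PPh3)3 reduces the monosubstituted vinyl group and leaves the trisubstituted alkene alone, turning the crotyl unit into the sec-butyl terminus.

**Step 10**
Reactants: 12 (2E,4R,5R)-3,5-dimethylhept-2-en-4-ol
Product: 13 (3R,4R)-3-hydroxy-4-methylhexan-2-one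
Conditions: O3, pyridine (3 equiv), CH2Cl2, −78 °C; careful concentration (volatile)
Reagents that add atoms: ozone [O-][O+]=O
Why: Reductive ozonolysis of the only remaining alkene gives the α-hydroxy methyl ketone without disturbing C4' or C5'.

**Step 11**
Reactants: 13 (3R,4R)-3-hydroxy-4-methylhexan-2-one
Product: 14 (3R,4R,5R)-3,5-dimethylhept-1-yne-3,4-diol
Conditions: ethynylmagnesium bromide (3 equiv), THF, −78 to 0 °C; aq NH4Cl
Reagents that add atoms: ethynylmagnesium bromide C#C[Mg]Br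
Why: Cram-chelate-controlled Grignard addition through the magnesium alkoxide of the C4' hydroxyl, with attack anti to the sec-butyl group, giving the 3',4'-syn diol with C3' (R).

**Step 12**
Reactants: 14 (3R,4R,5R)-3,5-dimethylhept-1-yne-3,4-diol
Product: 16 (1E,3R,4R,5R)-1-iodo-3,5-dimethylhept-1-ene-3,4-diol, via E-vinylstannane 15 (not isolated)
Conditions: Bu3SnH, PdCl2(PPh3)2 (2 mol%), THF, 0 °C; then I2, CH2Cl2, 0 °C
Reagents that add atoms: iodine II (tributyltin hydride CCCC[SnH](CCCC)CCCC leaves its tin only in 15)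
Why: Palladium-catalysed syn-hydrostannation puts tin on the terminal carbon, away from the quaternary carbinol, giving the (E)-stannane, and iododestannylation proceeds with retention of alkene geometry.

**Step 13**
Reactants: 9 1-[(4S,5R)-5-[(2S)-1-[(tert-butyldimethylsilyl)oxy]but-3-yn-2-yl]-2,2,4-trimethyl-1,3-dioxolan-4-yl]ethan-1-one; 16 (1E,3R,4R,5R)-1-iodo-3,5-dimethylhept-1-ene-3,4-diol
Product: 17 (4S)-4-[(4R,5S)-5-acetyl-2,2,5-trimethyl-1,3-dioxolan-4-yl]-5-[(tert-butyldimethylsilyl)oxy]-1-[(1E,3R,4R,5R)-3,4-dihydroxy-3,5-dimethylhept-1-en-1-yl]pent-2-yn-1-one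
Conditions: CO (5 bar), PdCl2(PPh3)2 (5 mol%), CuI (2 mol%), Et3N, THF, rt
Reagents that add atoms: carbon monoxide [C-]#[O+]
Why: Carbonylative Sonogashira coupling (oxidative addition to the vinyl iodide, CO insertion to the acylpalladium, coupling with the copper acetylide of 9), which supplies C3 from CO, keeps the (E)-alkene, and tolerates the free diol and the methyl ketone.

**Step 14**
Reactants: 17 (4S)-4-[(4R,5S)-5-acetyl-2,2,5-trimethyl-1,3-dioxolan-4-yl]-5-[(tert-butyldimethylsilyl)oxy]-1-[(1E,3R,4R,5R)-3,4-dihydroxy-3,5-dimethylhept-1-en-1-yl]pent-2-yn-1-one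
Product: 20 7,8-O-isopropylidene derivative of 21 (trans-fused dioxolane; 7S,8R,8aS; side chain 1E,3R,4R,5R), via desilylated ynone 18 (not isolated), via cyclohexanone enone 19 (not isolated)
Conditions: TBAF (1.5 equiv), THF, 0 °C to rt; then AcOH (10 equiv), 40 °C
Reagents that add atoms: none
Why: Proposed new method: fluoride removes the silyl group and the liberated alkoxide/fluoride base enolises the only enolisable ketone (the C6 acetyl, C7 being quaternary), the enolate adds 6-exo-dig to the ynone β-carbon C4a to close ring A and settles as a stabilised vinylogous 1,3-dicarbonyl anion, and on acidification the C1 hydroxyl condenses with the C3 carbonyl (six-membered hemiketal, then dehydration into conjugation) to close ring B as the vinylogous ester, with C8a never becoming a carbanion so its configuration is carried through; the closest known reaction types are base-mediated intramolecular Michael (Conia-ene-type) additions of ketone enolates to ynones and acid-catalysed cyclodehydration of δ-hydroxy enones to pyrans.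

**Step 15**
Reactants: 20 7,8-O-isopropylidene derivative of 21
Product: 21 (7S,8R,8aS)-3-[(1E,3R,4R,5R)-3,4-dihydroxy-3,5-dimethylhept-1-en-1-yl]-7,8-dihydroxy-7-methyl-1,7,8,8a-tetrahydro-6H-isochromen-6-one (CNP0291643.8)
Conditions: AcOH/H2O (4:1), 40 °C
Reagents that add atoms: none
Why: Acid hydrolysis of the strained trans-fused acetonide is fast under conditions mild enough for the vinylogous ester and the tertiary allylic alcohol, and no stereocentre is touched.

**Compound list**
1 | (E)-2-methylbut-2-enal (tiglic aldehyde) | C/C=C(\C)C=O | starting material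
2 | 4-vinyl-1,3-dioxolan-2-one (vinyl ethylene carbonate, racemic) | C=CC1COC(=O)O1 | starting material
3 | (2S,3R,4E)-2-ethenyl-4-methylhex-4-ene-1,3-diol | C/C=C(\C)[C@H](O)[C@@H](C=C)CO | intermediate
4 | (2E,4R,5S)-5-{[(tert-butyldimethylsilyl)oxy]methyl}-3-methylhepta-2,6-dien-4-ol | C/C=C(\C)[C@H](O)[C@@H](C=C)CO[Si](C)(C)C(C)(C)C | intermediate
5 | (3R,4S)-4-{[(tert-butyldimethylsilyl)oxy]methyl}-3-hydroxyhex-5-en-2-one | CC(=O)[C@H](O)[C@@H](C=C)CO[Si](C)(C)C(C)(C)C | intermediate
6 | (3R,4R,5S)-5-{[(tert-butyldimethylsilyl)oxy]methyl}-2,3-dimethylhepta-1,6-diene-3,4-diol | CC(=C)[C@@](C)(O)[C@H](O)[C@@H](C=C)CO[Si](C)(C)C(C)(C)C | intermediate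
7 | tert-butyldimethyl{[(2S)-2-[(4R,5R)-2,2,5-trimethyl-5-(prop-1-en-2-yl)-1,3-dioxolan-4-yl]but-3-en-1-yl]oxy}silane | CC(=C)[C@@]1(C)OC(C)(C)O[C@@H]1[C@@H](C=C)CO[Si](C)(C)C(C)(C)C | intermediate
8 | (2S)-2-[(4R,5S)-5-acetyl-2,2,5-trimethyl-1,3-dioxolan-4-yl]-3-[(tert-butyldimethylsilyl)oxy]propanal | CC(=O)[C@@]1(C)OC(C)(C)O[C@@H]1[C@@H](C=O)CO[Si](C)(C)C(C)(C)C | intermediate
9 | 1-[(4S,5R)-5-[(2S)-1-[(tert-butyldimethylsilyl)oxy]but-3-yn-2-yl]-2,2,4-trimethyl-1,3-dioxolan-4-yl]ethan-1-one | CC(=O)[C@@]1(C)OC(C)(C)O[C@@H]1[C@@H](C#C)CO[Si](C)(C)C(C)(C)C | intermediate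
10 | but-3-en-2-yl acetate (racemic) | CC(OC(C)=O)C=C | starting material
11 | (3R,4R,5E)-3,5-dimethylhepta-1,5-dien-4-ol | C=C[C@@H](C)[C@@H](O)/C(C)=C/C | intermediate
12 | (2E,4R,5R)-3,5-dimethylhept-2-en-4-ol | CC[C@@H](C)[C@@H](O)/C(C)=C/C | intermediate
13 | (3R,4R)-3-hydroxy-4-methylhexan-2-one | CC[C@@H](C)[C@@H](O)C(C)=O | intermediate
14 | (3R,4R,5R)-3,5-dimethylhept-1-yne-3,4-diol | CC[C@@H](C)[C@@H](O)[C@](C)(O)C#C | intermediate
15 | (1E,3R,4R,5R)-3,5-dimethyl-1-(tributylstannyl)hept-1-ene-3,4-diol | CC[C@@H](C)[C@@H](O)[C@](C)(O)/C=C/[Sn](CCCC)(CCCC)CCCC | intermediate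
16 | (1E,3R,4R,5R)-1-iodo-3,5-dimethylhept-1-ene-3,4-diol | CC[C@@H](C)[C@@H](O)[C@](C)(O)/C=C/I | intermediate
17 | (4S)-4-[(4R,5S)-5-acetyl-2,2,5-trimethyl-1,3-dioxolan-4-yl]-5-[(tert-butyldimethylsilyl)oxy]-1-[(1E,3R,4R,5R)-3,4-dihydroxy-3,5-dimethylhept-1-en-1-yl]pent-2-yn-1-one | CC[C@@H](C)[C@@H](O)[C@](C)(O)/C=C/C(=O)C#C[C@@H](CO[Si](C)(C)C(C)(C)C)[C@H]1OC(C)(C)O[C@]1(C)C(C)=O | intermediate
18 | (4S)-4-[(4R,5S)-5-acetyl-2,2,5-trimethyl-1,3-dioxolan-4-yl]-1-[(1E,3R,4R,5R)-3,4-dihydroxy-3,5-dimethylhept-1-en-1-yl]-5-hydroxypent-2-yn-1-one | CC[C@@H](C)[C@@H](O)[C@](C)(O)/C=C/C(=O)C#C[C@@H](CO)[C@H]1OC(C)(C)O[C@]1(C)C(C)=O | intermediate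
19 | (3aS,6Z,7S,7aR)-6-[(3E,5R,6R,7R)-5,6-dihydroxy-5,7-dimethyl-2-oxonon-3-en-1-ylidene]-7-(hydroxymethyl)-2,2,3a-trimethyltetrahydro-1,3-benzodioxol-4(3aH)-one | CC[C@@H](C)[C@@H](O)[C@](C)(O)/C=C/C(=O)/C=C1/CC(=O)[C@@]2(C)OC(C)(C)O[C@@H]2[C@@H]1CO | intermediate
20 | 7,8-O-isopropylidene derivative of 21 (7S,8R,8aS; trans-fused dioxolane; side chain 1E,3R,4R,5R) | CC[C@@H](C)[C@@H](O)[C@](C)(O)/C=C/C1=CC2=CC(=O)[C@@]3(C)OC(C)(C)O[C@@H]3[C@@H]2CO1 | intermediate
21 | (7S,8R,8aS)-3-[(1E,3R,4R,5R)-3,4-dihydroxy-3,5-dimethylhept-1-en-1-yl]-7,8-dihydroxy-7-methyl-1,7,8,8a-tetrahydro-6H-isochromen-6-one | CC[C@@H](C)[C@@H](O)[C@](C)(O)/C=C/C1=CC2=CC(=O)[C@@](C)(O)[C@H](O)[C@@H]2CO1 | target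

**Step count and risks**
Total steps: 15. Longest linear sequence: 10 (steps 1–7, 13, 14, 15 from tiglic aldehyde); the side-chain branch is steps 8–12.

Most likely to fail, first: step 14. The fluoride/alkoxide base may instead remove the propargylic C8a hydrogen (ynone to allenone, loss of the C8a centre) or add to the ynone. The fallback sets out from 17 and comes back at 20: the silyl ether is cleaved under acidic conditions with HF·pyridine to isolate alcohol 18, pyrrolidine is added to the ynone to give the β-pyrrolidinyl enone F4, a vinylogous amide that needs no base; warming F4 with AcOH in toluene lets the C5 enol displace pyrrolidine at C4a by addition–elimination (ring A, compound 19) and the same acid closes ring B to give 20.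

Second: step 13. Direct (non-carbonylative) coupling of the vinyl iodide can compete with CO insertion, and the ynone is sensitive to the amine. The fallback sets out from 16 and 9 and comes back at 17: 16 is formylated (Pd(PPh3)4, CO, Bu3SnH) to the (2E,4R,5R,6R)-4,5-dihydroxy-4,6-dimethyloct-2-enal F2, the zinc acetylide of 9 (Me2Zn, ProPhenol ligand, toluene) is added to F2 to give the propargylic alcohol F3 as a mixture at the new carbinol, and MnO2 oxidises F3 to 17.

Third: step 3. Over-ozonolysis of the vinyl group would destroy the C4a handle. The fallback sets out from 4 and comes back at 5: hydroxyl-directed m-CPBA epoxidation, which is strongly selective for the trisubstituted alkene, gives the epoxy alcohol F1 (either epoxide face is acceptable), and H5IO6 in aqueous THF cleaves the epoxide to ketone 5.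

**Further compounds**
F1 | step 3 | (1R,2S)-2-{[(tert-butyldimethylsilyl)oxy]methyl}-1-(2,3-dimethyloxiran-2-yl)but-3-en-1-ol (mixture at the oxirane carbons) | CC1OC1(C)[C@H](O)[C@@H](C=C)CO[Si](C)(C)C(C)(C)C
F2 | step 13 | (2E,4R,5R,6R)-4,5-dihydroxy-4,6-dimethyloct-2-enal | CC[C@@H](C)[C@@H](O)[C@](C)(O)/C=C/C=O
F3 | step 13 | (4S)-4-[(4R,5S)-5-acetyl-2,2,5-trimethyl-1,3-dioxolan-4-yl]-5-[(tert-butyldimethylsilyl)oxy]-1-[(1E,3R,4R,5R)-3,4-dihydroxy-3,5-dimethylhept-1-en-1-yl]pent-2-yn-1-ol (both C1 epimers) | CC[C@@H](C)[C@@H](O)[C@](C)(O)/C=C/C(O)C#C[C@@H](CO[Si](C)(C)C(C)(C)C)[C@H]1OC(C)(C)O[C@]1(C)C(C)=O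
F4 | step 14 | (2E,4S)-4-[(4R,5S)-5-acetyl-2,2,5-trimethyl-1,3-dioxolan-4-yl]-1-[(1E,3R,4R,5R)-3,4-dihydroxy-3,5-dimethylhept-1-en-1-yl]-5-hydroxy-3-(pyrrolidin-1-yl)pent-2-en-1-one | CC[C@@H](C)[C@@H](O)[C@](C)(O)/C=C/C(=O)/C=C(/N1CCCC1)[C@@H](CO)[C@H]2OC(C)(C)O[C@]2(C)C(C)=O
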